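Amounts first: c(first end groups) is 0.083 M, second end groups stand at 1.00 equiv, and c(one-sided end groups) and c(protic impurity) are 4.15 mM and 4.15 mM.

| flask | first end groups | second end groups | one-sided end groups | protic impurity | temperature | remark | time |
|---|---|---|---|---|---|---|---|
| summer | 0.083 M | 1 equiv | 4.15 mM | 4.15 mM | 5 °C | the very flask that is asked about, followed so far |  |
| midnight | 0.083 M | 1 equiv | 4.15 mM | 2.8 mM | 0 °C | run made earlier |  |
| flask | 0.083 M | 1.00 equiv | 4.15 mM | 4.15 mM | 5 °C |  | 4.0 d |

| run | time / h | links / % |
|---|---|---|
| summer | 8.00 | 48.5 |
| summer | 12.0 | 52.1 |
| summer | 20.0 | 53.2 |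
| summer | 25.0 | 52.3 |
| summer | 40.0 | 50.7 |
| summer | 60.0 | 46.5 |
| summer | 96.0 | 42.4 |
| midnight | 0.250 | 2.8 |
| midnight | 0.833 | 8.5 |
| midnight | 1.33 | 12.0 |
| midnight | 2.00 | 17.3 |
| midnight | 3.00 | 23.4 |
| midnight | 4.00 | 28.5 |
| midnight | 5.00 | 33.0 |

(each reading ± 0.5 percentage points)

- links, in percent of the first end groups first charged, at 4.0 d
- the remedy with the largest gain of links, or "none" below 2 percentage points (elm / cedar / maple / oak / none)
- links present, with what was taken out counted in, in percent of the first end groups first charged, after cedar
- links present, with what was taken out counted in, in percent of the first end groups first charged, after maple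

- elm: at 4.0 d add second end groups, 100% of the amount charged, then wait 4.0 d
- cedar: at 4.0 d raise the temperature by 25 K, then wait 4.0 d
- maple: change nothing and wait 4.0 d more
- oak: at 4.0 d take out 90% of the links then present, then wait 4.0 d

- removed links is counted in
- additions bring no volume worth counting

If each one-sided end group and each protic impurity removes one first end group, this flask has a usable share of 90.0% of its first end groups. That share is the reckoned ceiling on links. The charge of second end groups stands above that usable share.

It pays to count what is left rather than what is made. The summer reading at 96.0 h, the asked time, is 42.4% with a scatter of 0.5 percentage points, so links now stand near that value. The idle share, usable first end groups not in links, is then 48 points. At the highest reading, 53.2% at 20.0 h, it was 37 points, so the idle share has been growing since.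

A straight line through the last two readings puts links at 31.5% after maple, and that line is the weak link. The readings fell 4.2 points in 20.0 h, then 4.1 points in the longer 36.0 h. Over these two gaps the fall per hour is smaller in the later one, a reading that carries the scatter, so this reckoning sets maple above the line.

The forecast says 42.5% now, elm as best and 4% after cedar. It holds that “links continue down” to 32% after maple, close to the straight line at 31.5%, whereas this reckoning lets the fall slow.

The flask gives 42.5% now, 40.6% after maple and 66.7% after cedar, the best remedy being cedar.

    first end groups + second end groups → links (k = 2.40 M⁻¹ h⁻¹, Ea = 64.0 kJ mol⁻¹)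
    first end groups + one-sided end groups → capped ends (k = 150 M⁻¹ h⁻¹, Ea = 42.0 kJ mol⁻¹)
    first end groups + protic impurity → quenched substrate (k = 15.0 M⁻¹ h⁻¹, Ea = 55.0 kJ mol⁻¹)
    links ⇌ isomer of the product (K = 0.910, k = 0.0160 h⁻¹, Ea = 95.0 kJ mol⁻¹, ΔH = −49.0 kJ mol⁻¹)
    2 second end groups → self-condensation product (k = 0.430 M⁻¹ h⁻¹, Ea = 58.0 kJ mol⁻¹)
    (constants at 5 °C)

At the asked time the flask's idle share is 48 points, and free first end groups at 13.6% with isomer of the product at 34.0% together hold 48 points. Cedar shrinks the idle share to 23 points. The neighbour flask with 0.600 equiv of second end groups has the same usable share and 28.8% links, so its idle share is 61 points, and its free first end groups and isomer of the product hold 61 points.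

The readings are calculated with made-up constants, noise included.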